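**Plan**
- Retrosynthesis: the cyclohexanone ring is cut at the bond between the ketone carbon and one α-CH2 and at the bond between the carbinol carbon and its neighbouring CH2, which excises a CH2–CH2 unit. The palmitate C–O bond and the bond from the carbinol carbon to the side-chain CH2 are cut next.
- Enabling feature: in the 4-hydroxycyclohexanone ring the tertiary carbinol carbon and the ketone carbon stand 1,4 to each other. The hydroxyl oxygen, these two carbons and the two CH2 between them are a latent 2-methoxy-5-alkylfuran (ketone carbon = furan C2, carbinol carbon = furan C5, hydroxyl O = ring O). The other two ring CH2 are the olefinic carbons of an acrylate used as an ethylene surrogate.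
- Forward: 2-methoxyfuran is lithiated at C5 and opened onto ethylene oxide, then the alcohol is palmitoylated. A dearomatizing [4+2] cycloaddition with benzyl acrylate builds the carbocycle, and opening of the oxygen bridge unveils the tertiary hydroxyl.
- Helpers out: one telescoped hydrogenation, hydrogenolysis and acid hydrolysis/decarboxylation removes the CO2Bn activating group and the O-methyl and releases the ketone.
- Stereochemistry: the target has no stereocenter, so none has to be set. The stereocenters of the intermediates form without control and are all erased.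

Key step: step 3

Remark: the carbinol carbon of the target carries two constitutionally identical ring arms, so the compound is achiral and "single enantiomer" means the compound itself. Chiral intermediates are carried as racemates or diastereomer mixtures and are drawn without stereodescriptors.

Step 1
Reactants: 1 2-methoxyfuran; 2 ethylene oxide (oxirane)
Product: 5 2-(5-methoxyfuran-2-yl)ethanol, via (5-methoxyfuran-2-yl)lithium 3 (not isolated), via lithium 2-(5-methoxyfuran-2-yl)ethoxide 4 (not isolated)
Conditions: n-BuLi (1.05 equiv), THF, −78 → 0 °C; then 2 (2.5 M in THF, 1.5 equiv), 0 °C → rt; H2O quench (kept basic)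
Reagents that add atoms: none
Why: Directed α-lithiation of the furan at the free C5 position followed by SN2 opening of the epoxide by the furyllithium (heteroaryllithium/epoxide alkylation) should install the two-carbon hydroxyethyl arm; the basic quench protects the acid-labile 2-alkoxyfuran.

Step 2
Reactants: 5 2-(5-methoxyfuran-2-yl)ethanol; 6 hexadecanoyl chloride (palmitoyl chloride)
Product: 7 2-(5-methoxyfuran-2-yl)ethyl hexadecanoate
Conditions: Et3N (1.5 equiv), DMAP (5 mol %), CH2Cl2, 0 °C → rt
Reagents that add atoms: none
Why: DMAP-catalysed O-acylation of a primary alcohol with an acid chloride under basic conditions should leave the acid-sensitive methoxyfuran intact, and the ester caps the hydroxyl so that it cannot add to electrophilic intermediates later.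

Step 3
Reactants: 7 2-(5-methoxyfuran-2-yl)ethyl hexadecanoate; 8 benzyl acrylate
Product: 10 benzyl 5-[2-(hexadecanoyloxy)ethyl]-5-hydroxy-2-methoxycyclohexa-1,3-diene-1-carboxylate, via oxanorbornene cycloadduct 9 (not isolated)
Conditions: 8 (4 equiv, filtered through basic alumina), 2,6-lutidine (5 mol %), BHT (cat.), toluene (2 M), 70 °C, sealed tube; chromatography on Et3N-deactivated silica
Reagents that add atoms: none
Why: A normal-electron-demand Diels–Alder [4+2] cycloaddition of the electron-rich 2-alkoxyfuran with the acrylate, probably asynchronous with the bond from furan C5 to the acrylate β-carbon leading, should dearomatize the furan and form the ketone-carbon/α-carbon bond and the carbinol-carbon/CH2 bond together. The closest known reaction type is the Diels–Alder reaction of 2-methoxy-, 2-silyloxy- and 2-amidofurans with acrylates and maleic derivatives, followed by opening of the oxygen bridge. The six-membered carbocycle closes by suprafacial [4+2] cycloaddition to the 7-oxabicyclo[2.2.1]heptene 9; the bridge then opens by heterolysis of the ketal C–O bond, pushed by the methoxy lone pair, and loss of the acidic proton α to the ester gives the push–pull dienol ether 10, which makes the otherwise reversible furan cycloaddition irreversible. The three stereocenters of 9 arise without control as an endo/exo mixture of racemates and none needs control, since the ester-bearing carbon becomes sp2 in 10 and the carbinol carbon is no stereocenter in 13. The step needs regioselectivity (ester-bearing carbon bonded to the methoxy-bearing furan carbon), which the 2-methoxy group secures by placing the largest HOMO coefficient on C5 so that C5 bonds to the acrylate β-carbon; the alkyl group on C5 shuts off the substitution/rearomatization pathway, and the non-acidic medium keeps 10 from dehydrating to an arene.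

Step 4
Reactants: 10 benzyl 5-[2-(hexadecanoyloxy)ethyl]-5-hydroxy-2-methoxycyclohexa-1,3-diene-1-carboxylate
Product: 13 2-(1-hydroxy-4-oxocyclohexyl)ethyl hexadecanoate, via enol ether acid 11 (not isolated), via keto acid 12 (not isolated)
Conditions: H2 (1 atm), 10% Pd/C, Et3N (5 mol %), THF, rt; filter (Celite); then 1 M aq HCl, THF, 40 °C
Reagents that add atoms: water, O
Why: Heterogeneous hydrogenation should saturate the disubstituted ring alkene (removing the arene-hydrate character before any acid is present) and hydrogenolyse the benzyl ester while the tetrasubstituted push–pull enol ether survives; aqueous acid should then hydrolyse the β-methoxyacrylic acid to the β-keto acid, which decarboxylates (enol ether hydrolysis/β-keto acid decarboxylation), leaving the achiral hydroxy ketone with the palmitate untouched.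

**Compound list**
1 | 2-methoxyfuran | COc1ccco1 | starting material
2 | ethylene oxide (oxirane) | C1CO1 | starting material
3 | (5-methoxyfuran-2-yl)lithium | [Li]c1ccc(OC)o1 | intermediate
4 | lithium 2-(5-methoxyfuran-2-yl)ethoxide | [Li+].[O-]CCc1ccc(OC)o1 | intermediate
5 | 2-(5-methoxyfuran-2-yl)ethanol | COc1ccc(CCO)o1 | intermediate
6 | hexadecanoyl chloride (palmitoyl chloride) | CCCCCCCCCCCCCCCC(=O)Cl | starting material
7 | 2-(5-methoxyfuran-2-yl)ethyl hexadecanoate | CCCCCCCCCCCCCCCC(=O)OCCc1ccc(OC)o1 | intermediate
8 | benzyl acrylate | C=CC(=O)OCc1ccccc1 | starting material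
9 | benzyl 4-[2-(hexadecanoyloxy)ethyl]-1-methoxy-7-oxabicyclo[2.2.1]hept-5-ene-2-carboxylate (racemic, endo/exo mixture) | CCCCCCCCCCCCCCCC(=O)OCCC12CC(C(=O)OCc3ccccc3)C(OC)(O1)C=C2 | intermediate
10 | benzyl 5-[2-(hexadecanoyloxy)ethyl]-5-hydroxy-2-methoxycyclohexa-1,3-diene-1-carboxylate (racemic) | CCCCCCCCCCCCCCCC(=O)OCCC1(O)CC(C(=O)OCc2ccccc2)=C(OC)C=C1 | intermediate
11 | 5-[2-(hexadecanoyloxy)ethyl]-5-hydroxy-2-methoxycyclohex-1-ene-1-carboxylic acid (racemic) | CCCCCCCCCCCCCCCC(=O)OCCC1(O)CC(C(=O)O)=C(OC)CC1 | intermediate
12 | 5-[2-(hexadecanoyloxy)ethyl]-5-hydroxy-2-oxocyclohexane-1-carboxylic acid (racemic, diastereomer mixture) | CCCCCCCCCCCCCCCC(=O)OCCC1(O)CC(C(=O)O)C(=O)CC1 | intermediate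
13 | 2-(1-hydroxy-4-oxocyclohexyl)ethyl hexadecanoate | CCCCCCCCCCCCCCCC(=O)OCCC1(O)CCC(=O)CC1 | target

**Total step count:** 4
**Longest linear sequence:** 4 steps (from 2-methoxyfuran)

**Steps most likely to fail**

Step 3. The mono-activated dienophile may add too slowly, so that acrylate polymerization competes, and the arene-hydrate-type product may lose water and aromatize if traces of acid are present. The fallback gives up the cycloaddition and reaches the ring by oxidative dearomatization of a phenol; it sets out from 6 and comes back at 13. Palmitoyl chloride 6 would be combined with commercial tyrosol (4-(2-hydroxyethyl)phenol, OCCc1ccc(O)cc1) without base in dimethyl carbonate at rt, where only the aliphatic hydroxyl should be acylated, to give 2-(4-hydroxyphenyl)ethyl hexadecanoate F1. Oxidation with PhI(OAc)2 in MeCN–THF–H2O at 0 °C should give the p-quinol 4-[2-(hexadecanoyloxy)ethyl]-4-hydroxycyclohexa-2,5-dien-1-one F2. Hydrogenation of both ring alkenes (H2, Pd/C or Rh/Al2O3, EtOAc) should then give 13.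

Step 4. The tertiary allylic hydroxyl may be lost by hydrogenolysis before the ring alkene is saturated. The conjugated enol ether may also hydrolyse so slowly that the acid needed dehydrates the tertiary alcohol or cleaves the palmitate. The fallback moves the unmasking of the ketone from aqueous acid to fluoride by using a silyl instead of a methyl group on the furan oxygen; it sets out from 7 and comes back at 12.
- Mild hydrolysis of 7 (0.1 M HCl, THF–H2O, 0 °C, then Et3N) should give the butenolide 5-[2-(hexadecanoyloxy)ethyl]furan-2(5H)-one F3.
- Silylation (TIPSOTf, Et3N, CH2Cl2, 0 °C) should give 5-[2-(hexadecanoyloxy)ethyl]-2-(triisopropylsilyloxy)furan F4.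
- Cycloaddition with 8 (toluene, 60 °C) should give benzyl 4-[2-(hexadecanoyloxy)ethyl]-1-(triisopropylsilyloxy)-7-oxabicyclo[2.2.1]hept-5-ene-2-carboxylate F5.
- HF·pyridine in THF at 0 °C should open F5 to benzyl 5-[2-(hexadecanoyloxy)ethyl]-5-hydroxy-2-oxocyclohex-3-ene-1-carboxylate F6.
- Hydrogenation of F6 (H2, Pd/C, EtOAc, rt) should give 12, which decarboxylates on gentle warming to 13 without any mineral acid.

Step 1. Lithiation may compete at C3 next to the methoxy group, the epoxide may open slowly, and the methoxyfuran may hydrolyse on work-up. The fallback replaces the organolithium chemistry by electrophilic substitution and homologation; it sets out from 1 and comes back at 5. Vilsmeier–Haack formylation of 1 (POCl3, DMF, 0 °C; aqueous NaOAc work-up) should give 5-methoxyfuran-2-carbaldehyde F7. Wittig methylenation (Ph3P=CH2, THF, 0 °C) should give 2-ethenyl-5-methoxyfuran F8, to be used at once. Anti-Markovnikov hydroboration–oxidation (9-BBN, THF; then NaOH, H2O2) should give 5.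

**Further compounds**
F1 | step 3 | 2-(4-hydroxyphenyl)ethyl hexadecanoate | CCCCCCCCCCCCCCCC(=O)OCCc1ccc(O)cc1
F2 | step 3 | 4-[2-(hexadecanoyloxy)ethyl]-4-hydroxycyclohexa-2,5-dien-1-one | CCCCCCCCCCCCCCCC(=O)OCCC1(O)C=CC(=O)C=C1
F3 | step 4 | 5-[2-(hexadecanoyloxy)ethyl]furan-2(5H)-one (racemic) | CCCCCCCCCCCCCCCC(=O)OCCC1OC(=O)C=C1
F4 | step 4 | 5-[2-(hexadecanoyloxy)ethyl]-2-(triisopropylsilyloxy)furan | CCCCCCCCCCCCCCCC(=O)OCCc1ccc(O[Si](C(C)C)(C(C)C)C(C)C)o1
F5 | step 4 | benzyl 4-[2-(hexadecanoyloxy)ethyl]-1-(triisopropylsilyloxy)-7-oxabicyclo[2.2.1]hept-5-ene-2-carboxylate (racemic, endo/exo mixture) | CCCCCCCCCCCCCCCC(=O)OCCC12CC(C(=O)OCc3ccccc3)C(O[Si](C(C)C)(C(C)C)C(C)C)(O1)C=C2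
F6 | step 4 | benzyl 5-[2-(hexadecanoyloxy)ethyl]-5-hydroxy-2-oxocyclohex-3-ene-1-carboxylate (racemic, diastereomer mixture) | CCCCCCCCCCCCCCCC(=O)OCCC1(O)CC(C(=O)OCc2ccccc2)C(=O)C=C1
F7 | step 1 | 5-methoxyfuran-2-carbaldehyde | COc1ccc(C=O)o1
F8 | step 1 | 2-ethenyl-5-methoxyfuran | COc1ccc(C=C)o1
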